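The flask is judged against amber and green, which share its charges of starting material and second nucleophile and hold more first nucleophile.

| setting | amber | green | ochre | flask |
|---|---|---|---|---|
| starting material | 0.80 M | 0.80 M | 0.80 M | 0.80 M |
| first nucleophile | 1.1 M | 1.7 M | 0.76 M | 0.760 M |
| second nucleophile | 0.48 M | 0.48 M | 0.96 M | 0.480 M |
| remark | run made earlier | run made earlier | run made earlier |  |
| time |  |  |  | 8.0 min |

| run | time / min | target / % | other capture product / % |
|---|---|---|---|
| amber | 0.417 | 3 | 4 |
| amber | 1.33 | 10 | 14 |
| amber | 2.50 | 10 | 19 |
| amber | 3.00 | 14 | 15 |
| amber | 5.00 | 12 | 23 |
| amber | 6.00 | 14 | 22 |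
| amber | 8.00 | 15 | 26 |
| green | 0.667 | 4 | 2 |
| green | 1.00 | 6 | 7 |
| green | 1.33 | 12 | 8 |
| green | 2.50 | 14 | 13 |
| green | 3.00 | 14 | 14 |
| green | 5.00 | 14 | 12 |
| green | 8.00 | 18 | 16 |
| ochre | 1.50 | 4 | 14 |
| ochre | 3.00 | 2 | 34 |
| ochre | 5.00 | 4 | 37 |
| ochre | 6.00 | 3 | 41 |
| ochre | 8.00 | 1 | 45 |

(readings scatter by 2 percentage points)

- percent here means starting material units held: one side product counts as two
- what may be going on: starting material + target -> side product; starting material -> intermediate; first nucleophile + intermediate -> target; second nucleophile + intermediate -> other capture product; intermediate -> solvolysis product; second nucleophile + target -> over-reaction product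

- concentration of target at 8.0 min, in M
- concentration of other capture product at 8.0 min, in M

1. With that second nucleophile charge held and target's losses taken as equal, target's share of the intermediate is B/(B+K), with B the first nucleophile charge; K/(B+K) is the fraction left for the other exits. The target readings at 8.00 min, 15% in amber and 18% in green, give K = 0.984 M. This reading, the competition constant, is the first nucleophile concentration at which target's capture equals the other exits together.
2. From above: less first nucleophile lowers the share, so this estimate puts the flask below amber's reading of 0.120 M.
3. From below: the share falls at most in proportion to B, so this estimate puts the flask above 10.4%, or 0.0829 M.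
4. Tightened: K gives 12.4%, or 0.0991 M. Any positive K stays inside the bracket, though a scatter of 2 percentage points moves both ends.
5. The forecast gives 0.07 M and 0.23 M, holding that “Over-reaction trims the flask's target further”. Its target value lies below the bracket.

The flask gives 0.0969 M and 0.243 M; its target lies inside the bracket, against 0.0991 M from K.

    starting material + target → side product (k = 0.150 /M/min)
    starting material → intermediate (k = 0.200 /min)
    first nucleophile + intermediate → target (k = 170 /M/min)
    second nucleophile + intermediate → other capture product (k = 380 /M/min)
    intermediate → solvolysis product (k = 61.0 /min)
    second nucleophile + target → over-reaction product (k = 0.880 /M/min)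

At 2.48 min the flask's target is made 1.56 times faster than it is used up, each step net. The flask's target stands higher at 8.00 min, at 12.1%, than at 4.00 min, at 10.5%.

In a neighbour flask with 3.0 M of first nucleophile and all else unchanged, K gives 21.4% of target; the computed neighbour holds 19.8%, or 0.159 M.

The readings were generated by integration for an exercise.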